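**Retrosynthetic overview**

- Target 15 is reached from its tris(methyl ether) 13 by cleavage of the three aryl methyl ethers.
- Oxazinone ring: the C1–O2 bond comes from enol lactonization of keto acid 11; the N5–C4 bond comes from N-alkylation of pyrrole 7 with phenacyl bromide 8.
- Pyrrole ring: in the pyrrolo[2,1-c][1,4]oxazin-1-one core the C8–C8a bond joins the aryl-bearing C8 to the carboxyl-bearing C8a. These two carbons map onto an aryl ketone carbon and an oxalamide carbonyl carbon, so the bond is made by reductive oxo-amide coupling of 6 with low-valent titanium.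
- Precursor 6 comes from desoxyanisoin 1 by aminomethylenation with 2, exchange with ammonia and N-acylation with 5.
- Ring order: pyrrole first (step 4), oxazinone second (step 7); the three aryl rings are carried in from 1 and 8.

Key step: step 4

Remark: the target has no stereocentre. The only stereo-element in the route is the enaminone C=C geometry. Compound 3 is drawn as the E isomer expected for an amide-acetal condensation; this geometry is erased in step 2, where 4 settles as the hydrogen-bonded Z isomer.

**Step 1**
Reactants: 1 desoxyanisoin [1,2-bis(4-methoxyphenyl)ethanone]; 2 N,N-dimethylformamide dimethyl acetal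
Product: 3 (E)-3-(dimethylamino)-1,2-bis(4-methoxyphenyl)prop-2-en-1-one
Conditions: DMF-DMA (2 equiv.), toluene, 110 °C, MeOH distilled off
Reagents that add atoms: N,N-dimethylformamide dimethyl acetal, COC(OC)N(C)C
Why: Amide-acetal aminomethylenation (enaminone condensation): the CH2 of 1, acidified by the ketone and the aryl ring, adds to the iminium ion released from the acetal and methanol is lost twice, its removal driving the reaction.

**Step 2**
Reactants: 3 (E)-3-(dimethylamino)-1,2-bis(4-methoxyphenyl)prop-2-en-1-one
Product: 4 (Z)-3-amino-1,2-bis(4-methoxyphenyl)prop-2-en-1-one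
Conditions: NH4OAc (5 equiv.), EtOH, reflux
Reagents that add atoms: ammonium acetate, CC(=O)[O-].[NH4+]
Why: Vinylogous transamidation by conjugate addition of ammonia and elimination of volatile dimethylamine; the intramolecular N-H···O=C hydrogen bond of the primary enaminone should favour the Z geometry needed later.

**Step 3**
Reactants: 4 (Z)-3-amino-1,2-bis(4-methoxyphenyl)prop-2-en-1-one; 5 methyl chlorooxoacetate
Product: 6 methyl 2-{[(Z)-2,3-bis(4-methoxyphenyl)-3-oxoprop-1-enyl]amino}-2-oxoacetate
Conditions: pyridine (2 equiv.), CH2Cl2, 0 °C to rt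
Reagents that add atoms: methyl chlorooxoacetate, COC(=O)C(=O)Cl
Why: N-acylation of a primary enaminone by an acid chloride with pyridine as acid scavenger (amide formation); the α-carbon is fully substituted, so C-acylation cannot compete, and the N-H···O=C hydrogen bond should keep the product Z.

**Step 4**
Reactants: 6 methyl 2-{[(Z)-2,3-bis(4-methoxyphenyl)-3-oxoprop-1-enyl]amino}-2-oxoacetate
Product: 7 methyl 3,4-bis(4-methoxyphenyl)-1H-pyrrole-2-carboxylate
Conditions: TiCl3 / C8K (1:2, excess), DME, reflux, Ar; 6 added slowly to the preformed reagent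
Reagents that add atoms: none
Why: Low-valent titanium on graphite (from TiCl3 and two equivalents of C8K) transfers electrons to the diaryl ketone of 6, its most easily reduced carbonyl, and the titanium-bound ketyl or dianion carbon (future C8) attacks the neighbouring oxalamide carbonyl carbon (future C8a); the oxophilic metal then removes both oxygen atoms and leaves the C8=C8a bond of an aromatic pyrrole. The closest known reaction type is the McMurry-type intramolecular oxo-amide coupling that turns acylamino ketones into indoles and pyrroles. The one ring is closed in a 5-exo-trig mode (ring atoms N, C-H, C-aryl, ketone carbon, amide carbon; the attacked C=O lies outside the ring), and no stereocentre is formed. The step needs ketone-amide coupling to beat attack on the ester carbonyl and intermolecular pinacol coupling. The substrate should secure this because the N-H···O=C hydrogen bond of the Z-enaminone holds the two reacting carbons in a 1,5 relationship, so five-membered closure should be faster than six-membered closure onto the ester carbon or dimerization (helped by slow addition), and the amide carbonyl is activated by the adjacent ester and by delocalization of the nitrogen lone pair into the enone. Aromatization makes the deoxygenation irreversible, and the product, which has no ketone left, should be inert to the reagent.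

**Step 5**
Reactants: 7 methyl 3,4-bis(4-methoxyphenyl)-1H-pyrrole-2-carboxylate; 8 2-bromo-1-(4-methoxyphenyl)ethanone
Product: 9 methyl 1-[2-(4-methoxyphenyl)-2-oxoethyl]-3,4-bis(4-methoxyphenyl)-1H-pyrrole-2-carboxylate
Conditions: K2CO3, acetone, reflux
Reagents that add atoms: 2-bromo-1-(4-methoxyphenyl)ethanone, COc1ccc(C(=O)CBr)cc1
Why: SN2 N-alkylation of the pyrrolide anion, whose N-H is acidified by the 2-ester, with a highly reactive α-bromo ketone under mild carbonate conditions.

**Step 6**
Reactants: 9 methyl 1-[2-(4-methoxyphenyl)-2-oxoethyl]-3,4-bis(4-methoxyphenyl)-1H-pyrrole-2-carboxylate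
Product: 11 1-[2-(4-methoxyphenyl)-2-oxoethyl]-3,4-bis(4-methoxyphenyl)-1H-pyrrole-2-carboxylic acid, via potassium carboxylate 10 (not isolated)
Conditions: KOH, EtOH/H2O, reflux; then aq. HCl, 0 °C
Reagents that add atoms: potassium hydroxide, [K+].[OH-]
Why: Saponification (acyl-oxygen cleavage by hydroxide) of the methyl ester, the only hydrolysable group in 9, then protonation of the carboxylate; aryl ethers and the ketone are inert to aqueous hydroxide.

**Step 7**
Reactants: 11 1-[2-(4-methoxyphenyl)-2-oxoethyl]-3,4-bis(4-methoxyphenyl)-1H-pyrrole-2-carboxylic acid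
Product: 13 3,7,8-tris(4-methoxyphenyl)-1H-pyrrolo[2,1-c][1,4]oxazin-1-one, via mixed acetic anhydride 12 (not isolated)
Conditions: Ac2O, NaOAc, 120 °C
Reagents that add atoms: none
Why: Classical Ac2O/NaOAc enol lactonization of a keto acid: the acid is activated as mixed anhydride 12 and the acetate-enolized aryl ketone is O-acylated in a 6-exo-trig closure forming the C1–O2 bond, C-acylation being impossible because it would need a four-membered ring.

**Step 8**
Reactants: 13 3,7,8-tris(4-methoxyphenyl)-1H-pyrrolo[2,1-c][1,4]oxazin-1-one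
Product: 15 3,7,8-tris(4-hydroxyphenyl)-1H-pyrrolo[2,1-c][1,4]oxazin-1-one (target), via tris(dibromoboryl) ether 14 (not isolated)
Conditions: BBr3 (6 equiv.), CH2Cl2, −78 °C to rt; then H2O, 0 °C
Reagents that add atoms: none
Why: Lewis-acid cleavage of aryl methyl ethers by BBr3 (O–B complexation, bromide attack on the methyl carbon) with hydrolysis of the aryl borates on work-up; the lactone carbonyl, a vinylogous carbamate conjugated with the pyrrole nitrogen, is a poor electrophile and should survive at low temperature.

**Compound list**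

1 | desoxyanisoin, 1,2-bis(4-methoxyphenyl)ethanone | COc1ccc(CC(=O)c2ccc(OC)cc2)cc1 | starting material
2 | N,N-dimethylformamide dimethyl acetal | COC(OC)N(C)C | starting material
3 | (E)-3-(dimethylamino)-1,2-bis(4-methoxyphenyl)prop-2-en-1-one | CN(C)/C=C(\c1ccc(OC)cc1)C(=O)c1ccc(OC)cc1 | intermediate
4 | (Z)-3-amino-1,2-bis(4-methoxyphenyl)prop-2-en-1-one | N/C=C(/c1ccc(OC)cc1)C(=O)c1ccc(OC)cc1 | intermediate
5 | methyl chlorooxoacetate | COC(=O)C(=O)Cl | starting material
6 | methyl 2-{[(Z)-2,3-bis(4-methoxyphenyl)-3-oxoprop-1-enyl]amino}-2-oxoacetate | COC(=O)C(=O)N/C=C(/c1ccc(OC)cc1)C(=O)c1ccc(OC)cc1 | intermediate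
7 | methyl 3,4-bis(4-methoxyphenyl)-1H-pyrrole-2-carboxylate | COC(=O)c1[nH]cc(-c2ccc(OC)cc2)c1-c1ccc(OC)cc1 | intermediate
8 | 2-bromo-1-(4-methoxyphenyl)ethanone | COc1ccc(C(=O)CBr)cc1 | starting material
9 | methyl 1-[2-(4-methoxyphenyl)-2-oxoethyl]-3,4-bis(4-methoxyphenyl)-1H-pyrrole-2-carboxylate | COC(=O)c1n(CC(=O)c2ccc(OC)cc2)cc(-c2ccc(OC)cc2)c1-c1ccc(OC)cc1 | intermediate
10 | potassium 1-[2-(4-methoxyphenyl)-2-oxoethyl]-3,4-bis(4-methoxyphenyl)-1H-pyrrole-2-carboxylate (not isolated) | [K+].[O-]C(=O)c1n(CC(=O)c2ccc(OC)cc2)cc(-c2ccc(OC)cc2)c1-c1ccc(OC)cc1 | intermediate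
11 | 1-[2-(4-methoxyphenyl)-2-oxoethyl]-3,4-bis(4-methoxyphenyl)-1H-pyrrole-2-carboxylic acid | OC(=O)c1n(CC(=O)c2ccc(OC)cc2)cc(-c2ccc(OC)cc2)c1-c1ccc(OC)cc1 | intermediate
12 | acetic 1-[2-(4-methoxyphenyl)-2-oxoethyl]-3,4-bis(4-methoxyphenyl)-1H-pyrrole-2-carboxylic anhydride (not isolated) | CC(=O)OC(=O)c1n(CC(=O)c2ccc(OC)cc2)cc(-c2ccc(OC)cc2)c1-c1ccc(OC)cc1 | intermediate
13 | 3,7,8-tris(4-methoxyphenyl)-1H-pyrrolo[2,1-c][1,4]oxazin-1-one | O=c1oc(-c2ccc(OC)cc2)cn2cc(-c3ccc(OC)cc3)c(-c3ccc(OC)cc3)c12 | intermediate
14 | 3,7,8-tris[4-(dibromoboryloxy)phenyl]-1H-pyrrolo[2,1-c][1,4]oxazin-1-one (not isolated) | O=c1oc(-c2ccc(OB(Br)Br)cc2)cn2cc(-c3ccc(OB(Br)Br)cc3)c(-c3ccc(OB(Br)Br)cc3)c12 | intermediate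
15 | 3,7,8-tris(4-hydroxyphenyl)-1H-pyrrolo[2,1-c][1,4]oxazin-1-one | O=c1oc(-c2ccc(O)cc2)cn2cc(-c3ccc(O)cc3)c(-c3ccc(O)cc3)c12 | target

**Step count**

Total steps: 8. Longest linear sequence: 8 steps (1 to 15); compounds 2, 5 and 8 enter as purchased reagents.

**Steps most likely to fail, with fallbacks**

Step 4 (reductive ring closure). The ketone may be over-reduced to the alcohol or methylene stage before it couples, and intermolecular pinacol coupling, attack on the ester carbonyl or reductive loss of the N-acyl group may compete. The fallback makes the same C8–C8a bond by polar condensation and no reduction. It sets out from 3 and comes back at 7. Heating 3 with methyl glycinate hydrochloride in methanol should exchange the dimethylamino group and give methyl N-[(Z)-2,3-bis(4-methoxyphenyl)-3-oxoprop-1-enyl]glycinate F1. NaOMe in refluxing methanol should then close the pyrrole by intramolecular aldol-type condensation of the glycinate α-carbon onto the aryl ketone and loss of water, giving 7.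

Step 8 (ether cleavage). The enol lactone may be opened by the Lewis acid or during the aqueous quench, or the third methyl ether may be cleaved incompletely. The fallback moves the demethylation ahead of ring closure and ends with a mild deacylation. It sets out from 11 and comes back at 15. BBr3 in CH2Cl2 followed by aqueous work-up should convert 11 into 3,4-bis(4-hydroxyphenyl)-1-[2-(4-hydroxyphenyl)-2-oxoethyl]-1H-pyrrole-2-carboxylic acid F2. Ac2O/NaOAc should then close the lactone and acetylate the phenols in one operation to give 3,7,8-tris(4-acetoxyphenyl)-1H-pyrrolo[2,1-c][1,4]oxazin-1-one F3. Solvolysis of the aryl acetates with NH4OAc in aqueous methanol at room temperature, conditions selective for phenolic acetates, should release 15.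

Step 7 (enol lactonization). Enolization of the aryl ketone may be too slow under acetate buffering, so that the hot mixed anhydride undergoes intermolecular acyl transfer or decarboxylation instead of ring closure. The fallback uses a discrete acyl chloride and base-induced enolate O-acylation at low temperature. It sets out from 11 and comes back at 13. Oxalyl chloride with catalytic DMF in CH2Cl2 at 0 °C should give 1-[2-(4-methoxyphenyl)-2-oxoethyl]-3,4-bis(4-methoxyphenyl)-1H-pyrrole-2-carbonyl chloride F4. Triethylamine at 0 °C to room temperature should then enolize the ketone and close the six-membered enol lactone to 13.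

**Further compounds**

F1 | step 4 | methyl N-[(Z)-2,3-bis(4-methoxyphenyl)-3-oxoprop-1-enyl]glycinate | COC(=O)CN/C=C(/c1ccc(OC)cc1)C(=O)c1ccc(OC)cc1
F2 | step 8 | 3,4-bis(4-hydroxyphenyl)-1-[2-(4-hydroxyphenyl)-2-oxoethyl]-1H-pyrrole-2-carboxylic acid | OC(=O)c1n(CC(=O)c2ccc(O)cc2)cc(-c2ccc(O)cc2)c1-c1ccc(O)cc1
F3 | step 8 | 3,7,8-tris(4-acetoxyphenyl)-1H-pyrrolo[2,1-c][1,4]oxazin-1-one | O=c1oc(-c2ccc(OC(C)=O)cc2)cn2cc(-c3ccc(OC(C)=O)cc3)c(-c3ccc(OC(C)=O)cc3)c12
F4 | step 7 | 1-[2-(4-methoxyphenyl)-2-oxoethyl]-3,4-bis(4-methoxyphenyl)-1H-pyrrole-2-carbonyl chloride | O=C(Cl)c1n(CC(=O)c2ccc(OC)cc2)cc(-c2ccc(OC)cc2)c1-c1ccc(OC)cc1
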